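**Assumption:** the SMILES is read as (R) at the diaryl methine carbon and (S) at the carbinol carbon. Compounds 4, 8, 10, 13 and both chiral catalysts are taken as purchased.

## Retrosynthetic overview

1. Epicalyxin B ⇒ global MOM removal and Claisen–Schmidt condensation: acetophenone 12 + aldehyde 13.
2. Key disconnection is C(sp3)–C(alkenyl) at the methine, not aryl–C: alkenylboronic acid 11 adds enantioselectively to an o-quinone methide made by dearomatising the phloracetophenone ring of benzhydryl ether 5. This sets the (R) methine centre.
3. 5 ⇒ aryl-Grignard addition to keto-aldehyde 3 ⇒ acetylation of C2v-symmetric 2,6-dihydroxy-4-methoxybenzaldehyde 2 (two homotopic sites, so the ring pattern is fixed by symmetry) ⇒ 2,4,6-trimethoxybenzaldehyde 1.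
4. 11 ⇒ hydroboration of (S)-homopropargylic alcohol 9 ⇒ catalytic asymmetric propargylation of aldehyde 7 (sets the (S) carbinol) ⇒ Heck reaction of aryl iodide 4 with allyl alcohol.
5. No rings are formed. All three benzene rings are purchased; the A-ring is only transiently dearomatised and rearomatised in the key step.

## Route

**Step 1**
Reactants: 1, 2,4,6-trimethoxybenzaldehyde
Product: 2, 2,6-dihydroxy-4-methoxybenzaldehyde
Conditions: AlCl3 (4 equiv), CH2Cl2, 0 °C → reflux; 1 M HCl
Reagents that add atoms: none
Why: Chelation-directed Lewis-acid demethylation cleaves only the two methoxy groups ortho to the aldehyde, leaving the para OMe and giving a C2v-symmetric ring.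

**Step 2**
Reactants: 2
Product: 3, 3-acetyl-2,6-dihydroxy-4-methoxybenzaldehyde
Conditions: AcOH, BF3·OEt2 (4 equiv), 85 °C; then NaOAc, MeOH/H2O, 60 °C
Reagents that add atoms: acetic acid, CC(=O)O
Why: Friedel–Crafts (Fries-type) C-acetylation of the phloroglucinol-type ring, where C3 and C5 are homotopic so one regioisomer forms, with CHO between two OH and acetyl between OH and OMe as the target requires.

**Step 3**
Reactants: 3; 4, 1-iodo-4-(methoxymethoxy)benzene
Product: 5, 1-{3-[ethoxy(4-(methoxymethoxy)phenyl)methyl]-2,4-dihydroxy-6-methoxyphenyl}ethan-1-one (racemic at the benzylic carbon)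
Conditions: 4, i-PrMgCl·LiCl, THF, −20 °C; then 3 (ArMg 4 equiv), −40 → 0 °C; NH4Cl; crude carbinol, EtOH, PPTS (10 mol%), rt
Reagents that add atoms: aryl Grignard from 4, COCOc1ccc([Mg]Cl)cc1; ethanol, CCO
Why: After phenol deprotonation the aryl Grignard adds to the aldehyde in preference to the di-ortho-substituted, enolisable aryl methyl ketone, and the labile bis(o-hydroxy)benzhydrol is trapped via its o-quinone methide as the ethyl ether; this benzylic centre is erased in step 7.

**Step 4**
Reactants: 4; 6, allyl alcohol
Product: 7, 3-[4-(methoxymethoxy)phenyl]propanal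
Conditions: Pd(OAc)2 (3 mol%), n-Bu4NCl, NaHCO3, DMF, 45 °C
Reagents that add atoms: none other than reactant 6 (C=CCO)
Why: Jeffery–Heck arylation of allyl alcohol, where β-hydride elimination toward the carbinol gives the enol and hence the saturated aldehyde.

**Step 5**
Reactants: 7; 8, allenylboronic acid pinacol ester
Product: 9, (S)-1-[4-(methoxymethoxy)phenyl]hex-5-yn-3-ol
Conditions: (R)-TRIP phosphoric acid (5 mol%), 4 Å MS, toluene, −20 °C
Reagents that add atoms: none other than reactant 8 (C=C=CB1OC(C)(C)C(C)(C)O1)
Why: Chiral phosphoric acid-catalysed SE2′ propargylation through a closed six-membered transition state; Re-face attack is expected for (R)-TRIP and corresponds to (S) here, at roughly 90% ee, with the sense to be confirmed by Mosher analysis (use ent-catalyst if reversed).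

**Step 6**
Reactants: 9; 10, catecholborane
Product: 11, [(1E,4S)-4-hydroxy-6-(4-(methoxymethoxy)phenyl)hex-1-en-1-yl]boronic acid
Conditions: catecholborane (2.5 equiv), Cy2BH (10 mol%), THF, rt → 40 °C; then H2O
Reagents that add atoms: catecholborane, B1Oc2ccccc2O1 (boron); water, O
Why: Syn, anti-Markovnikov hydroboration of the terminal alkyne gives the (E)-alkenylboronate; one extra equivalent of borane is consumed by the free OH and released on hydrolysis, and the carbinol centre is untouched.

**Step 7 (key step)**
Reactants: 5; 11
Product: 12, 1-{2,4-dihydroxy-3-[(1R,2E,5S)-5-hydroxy-1,7-bis(4-(methoxymethoxy)phenyl)hept-2-en-1-yl]-6-methoxyphenyl}ethan-1-one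
Conditions: 11 (1.5 equiv, pre-esterified in situ with EtOH/4 Å MS), 3,3′-Br2-BINOL (15 mol%, enantiomer chosen for the (R) methine centre of 12), 4 Å MS, PhCF3, 40 °C
Reagents that add atoms: none
Why: Proposed new method: boron-assisted loss of EtOH from 5 dearomatises the A-ring to an o-quinone methide, and the BINOL-exchanged alkenylboronate bound to the quinone methide oxygen transfers its alkenyl group to the exocyclic carbon through a closed six-membered transition state with retention of E geometry and rearomatisation; the closest known reaction is the chiral biphenol-catalysed enantioselective addition of alkenyl/aryl boronates to o-quinone methides from o-hydroxybenzyl ethers, here extended to a doubly ortho-hydroxylated, acyl-bearing ring and a hydroxyl-bearing boronate. The methine centre is catalyst-controlled (the remote carbinol has no influence); the sense of induction is to be checked on the first run against epicalyxin B/calyxin B data.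

**Step 8**
Reactants: 12; 13, 4-(methoxymethoxy)benzaldehyde
Product: 14, (E)-1-{2,4-dihydroxy-3-[(1R,2E,5S)-5-hydroxy-1,7-bis(4-(methoxymethoxy)phenyl)hept-2-en-1-yl]-6-methoxyphenyl}-3-(4-(methoxymethoxy)phenyl)prop-2-en-1-one
Conditions: KOH (50% aq., 15 equiv), EtOH, rt, Ar; AcOH to pH 5, 0 °C
Reagents that add atoms: none other than reactant 13 (COCOc1ccc(C=O)cc1)
Why: Claisen–Schmidt condensation of a 2′,4′-dihydroxyacetophenone with a non-phenolic aldehyde gives the (E)-chalcone; MOM ethers, the isolated alkene, the secondary alcohol and the non-acidic methine centre are stable to hydroxide.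

**Step 9**
Reactants: 14
Product: 15, epicalyxin B
Conditions: 3 M HCl (aq.)/MeOH, rt → 40 °C
Reagents that add atoms: none
Why: Mild acidic acetal cleavage removes the three phenolic MOM groups, with MeOH scavenging formaldehyde, as in xanthohumol-type endgames on the same A-ring; no stereocentre is ionisable under these conditions.

## Compound list

1 | 2,4,6-trimethoxybenzaldehyde | COc1cc(OC)c(C=O)c(OC)c1 | starting material
2 | 2,6-dihydroxy-4-methoxybenzaldehyde | COc1cc(O)c(C=O)c(O)c1 | intermediate
3 | 3-acetyl-2,6-dihydroxy-4-methoxybenzaldehyde | COc1cc(O)c(C=O)c(O)c1C(C)=O | intermediate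
4 | 1-iodo-4-(methoxymethoxy)benzene | COCOc1ccc(I)cc1 | starting material
5 | 1-{3-[ethoxy(4-(methoxymethoxy)phenyl)methyl]-2,4-dihydroxy-6-methoxyphenyl}ethan-1-one (racemic) | CCOC(c1ccc(OCOC)cc1)c1c(O)cc(OC)c(C(C)=O)c1O | intermediate
6 | allyl alcohol | C=CCO | starting material
7 | 3-[4-(methoxymethoxy)phenyl]propanal | O=CCCc1ccc(OCOC)cc1 | intermediate
8 | allenylboronic acid pinacol ester | C=C=CB1OC(C)(C)C(C)(C)O1 | starting material
9 | (S)-1-[4-(methoxymethoxy)phenyl]hex-5-yn-3-ol | C#CC[C@@H](O)CCc1ccc(OCOC)cc1 | intermediate
10 | catecholborane | B1Oc2ccccc2O1 | starting material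
11 | [(1E,4S)-4-hydroxy-6-(4-(methoxymethoxy)phenyl)hex-1-en-1-yl]boronic acid | OB(O)/C=C/C[C@@H](O)CCc1ccc(OCOC)cc1 | intermediate
12 | 1-{2,4-dihydroxy-3-[(1R,2E,5S)-5-hydroxy-1,7-bis(4-(methoxymethoxy)phenyl)hept-2-en-1-yl]-6-methoxyphenyl}ethan-1-one | COc1cc(O)c([C@H](/C=C/C[C@@H](O)CCc2ccc(OCOC)cc2)c2ccc(OCOC)cc2)c(O)c1C(C)=O | intermediate
13 | 4-(methoxymethoxy)benzaldehyde | COCOc1ccc(C=O)cc1 | starting material
14 | tris-MOM epicalyxin B (name as in step 8) | COc1cc(O)c([C@H](/C=C/C[C@@H](O)CCc2ccc(OCOC)cc2)c2ccc(OCOC)cc2)c(O)c1C(=O)/C=C/c1ccc(OCOC)cc1 | intermediate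
15 | epicalyxin B | COc1cc(O)c([C@H](/C=C/C[C@@H](O)CCc2ccc(O)cc2)c2ccc(O)cc2)c(O)c1C(=O)/C=C/c1ccc(O)cc1 | target

## Summary

Total steps: 9. Longest linear sequence: 6 (steps 1, 2, 3, 7, 8, 9, or equally 4, 5, 6, 7, 8, 9).

Steps most likely to fail:

1. **Step 7 (key step).** Risks are low ee from mixed o-quinone methide geometry (two ortho oxygens), boron sequestration by the acetyl/2′-OH chelate, quinone methide oligomerisation, and an unverified sense of induction. Fallback: abandon the quinone methide and set the methine centre by Ir/phosphoramidite-catalysed branched-selective allylic C-alkylation of a 4-O-MOM phloracetophenone with 4-(MOMO)cinnamyl methyl carbonate, then join the chain by cross-metathesis with the (S)-homoallylic alcohol made by asymmetric allylation of 7.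
2. **Step 3.** Risks are poor aldehyde-versus-ketone selectivity on the dianion, sluggish addition, and decomposition of the very labile benzhydrol or ether. Fallback: replace the Grignard with Rh(I)-catalysed addition of 4-(methoxymethoxy)phenylboronic acid to aldehyde 3 (neutral, aldehyde-selective, tolerant of free phenols) and take the crude carbinol straight into step 7 without forming the ether.
3. **Step 2.** Risks are protodeformylation or incomplete C-acylation of the formyl-deactivated ring. Fallback: reverse the order of carbonyl introduction: start from commercial 2,4-dihydroxy-6-methoxyacetophenone and install the aldehyde carbon by Mg-mediated ortho-formylation or Vilsmeier formylation, separating the 3-formyl isomer (= 3) from the 5-formyl isomer.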